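One lifetime of G, the time in which a first-order loss cuts it by the factor e, was my unit for this flask.

| flask | G | L | remark | time | volume of the second phase over the first |
|---|---|---|---|---|---|
| birch | 20 mM | 8 mM | run made earlier |  |  |
| flask | 10 mM | 8.00 mM |  | 5.0 h | 0.25 |

birch run (percent of the G charged)

| time / min | D / % | G / % |
|---|---|---|
| 2.50 | 3 | 92 |
| 5.00 | 0 | 92 |
| 8.00 | 1 | 85 |
| 15.0 | 1 | 74 |
| 30.0 | 0 | 53 |

(scatter of a reading: 2 percentage points)

- in the second phase: L; everything else is in the first
- charges count per volume of the first phase; a concentration in a rate is the amount of a species over the volume of its own phase; every rate counts per litre of the first phase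
- the earlier runs were read with a standard deviation of 2 percentage points
- the earlier runs hold the two phases in the same ratio of volumes as the flask asked about
- what has gone from G into another species counts as reacted, even if it can come back

- amount of D at 5.0 h, in percent of the G charged
- part of the G charged that has reacted at 5.0 h

From the last birch reading of G I took a first-order constant (pseudo-first-order, on my assumption that L stayed in the background), k = 1.27 h⁻¹. Folded with the time, it gave the lifetime count N = k·t, the time asked for in lifetimes of G: 6.35 for the flask. A count of zero means no G has gone, and each unit cuts G by e, so I reckoned 0.175% of G left and 99.8% reacted.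

Was one number enough? The birch reading at 15.0 min gave k = 1.20 h⁻¹, against the first value of 1.27 h⁻¹. But the birch readings stop at a count of 0.635, and the flask asks for ten times that, so the reckoning ran far past the last reading it came from. N also gave me no figure for D, whose birch readings stayed at or below 3%, with a scatter of 2 percentage points.

The forecast said “G should be nearly gone unless the first step is reversible”. It put D at 13% (1% to 55%) and reacted G at 96% (70% to 100%). My own reckoning put reacted G higher than the forecast did, and unlike the forecast it gave no figure for D.

The flask gave D 12.2% and reacted G 69.8%.

    J ⇌ L, rate k1*([J] - [L]/K1) per volume of the first phase (partition coefficient = 40.0, kL = 7.90 × 10⁻⁴ s⁻¹)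
    G + J → D (k = 0.0410 M⁻¹ s⁻¹)
    2 J → Z (k = 0.0180 M⁻¹ s⁻¹)
    G ⇌ E (K = 1.80, k = 3.80 × 10⁻⁴ s⁻¹)
    J + D → X (k = 0.0230 M⁻¹ s⁻¹)

The 30% of G left in the flask at 5.0 h amounts to a count of 1.20, against N = 6.35, with E at 56.2%. The relaxation half-life of G and E by their own step, 0.326 h, is short against that time. The neighbouring flask, the same one read at 20 h, has N = 25.4, but its G left, 23%, amounts to a count of 1.47. In that neighbour 76.8% had reacted and D stood at 24.4% of the G charged.

Readings and results were generated by integration for an exercise, noise included.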